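The retrosynthesis cuts, in this order: the four O-benzyl bonds, C4''-C4a'' (opening ring C''), the O1''-C2'' aryl ether bond, the C3-C6'' biaryl bond, and the C3-I bond of a benzylated apigenin.
Enabling feature: while ring C'' is open, ring A'' is a 2,4,6-trioxygenated phenyl group on C3, symmetric about the C6''···C8a'' line. The oxygen para to C3 is the future O1''. The two CH carbons next to it (future C4a'' and C8'') are equivalent, so closure at either gives the same 6''-linked chroman.
Forward order: rings A, B and C come intact from apigenin, and ring A'' (phloroglucinol) is joined to C3 by Negishi coupling. Ring B'' with C2''-C4'' (from 4'-(benzyloxy)acetophenone) is attached to the para oxygen, ring C'' closes last, and global debenzylation follows.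
Stereochemistry: C2'' is the only stereocentre. An (R)-carbinol from Ru/(S)-SEGPHOS hydrogenation of a beta-keto ester is inverted to S in the Mitsunobu etherification and is not touched afterwards.

Key step: step 12

Assumption: rotation about the C3-C6'' biaryl axis is taken to be fast on the preparative time scale (both ortho substituents on ring A'' are hydroxyl groups), so C2'' is the only stereogenic element to be controlled.

Step 1
Reactants: 1 apigenin
Product: 2 tri-O-benzylapigenin (5,7-bis(benzyloxy)-2-[4-(benzyloxy)phenyl]chromen-4-one)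
Conditions: BnBr (4 equiv), K2CO3, DMF, 80 °C
Reagents that add atoms: benzyl bromide, BrCc1ccccc1
Why: Williamson ether synthesis; excess benzyl bromide and heating in DMF should also alkylate the chelated 5-OH, so all three phenols carry a group that leaves in one final operation.

Step 2
Reactants: 2 tri-O-benzylapigenin
Product: 4 tri-O-benzyl-3-iodoapigenin (5,7-bis(benzyloxy)-2-[4-(benzyloxy)phenyl]-3-iodochromen-4-one), via 3-lithioflavone 3 (not isolated)
Conditions: LiN(i-Pr)2 (1.3 equiv), THF, -78 °C; then I2, -78 °C to -20 °C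
Reagents that add atoms: iodine, [I][I]
Why: Carbonyl-directed deprotonation of the vinylic C3-H of a flavone followed by an iodine quench is a known route to 3-iodoflavones, and it avoids electrophilic iodination, which would attack C6/C8 of the electron-rich ring A.

Step 3
Reactants: 5 phloroglucinol
Product: 6 1,3,5-tris(methoxymethoxy)benzene
Conditions: NaH, MOMCl, DMF, 0 °C to rt
Reagents that add atoms: chloromethyl methyl ether, COCCl
Why: Threefold O-alkylation (acetal protection) gives a symmetric arene whose MOM groups direct the later lithiation and can be removed by acid without touching benzyl ethers.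

Step 4
Reactants: 6 1,3,5-tris(methoxymethoxy)benzene; 4 tri-O-benzyl-3-iodoapigenin
Product: 9 tri-O-benzyl-3-[2,4,6-tris(methoxymethoxy)phenyl]apigenin, via aryllithium 7 (not isolated), via arylzinc chloride 8 (not isolated)
Conditions: 6 (1.5 equiv), n-BuLi, THF, 0 °C; ZnCl2, 0 °C to rt; then 4, Pd2(dba)3 (2.5 mol %), RuPhos (10 mol %), THF, 65 °C
Reagents that add atoms: none
Why: Directed ortho-metalation between two MOM ethers (all three CH positions are equivalent), transmetalation to zinc and Negishi coupling with zerovalent palladium and a bulky dialkylbiarylphosphine is established for doubly ortho-substituted partners, the arylzinc spares the pyranone carbonyl, and it avoids the protodeboronation expected of the corresponding boronic acid.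

Step 5
Reactants: 9 tri-O-benzyl-3-[2,4,6-tris(methoxymethoxy)phenyl]apigenin
Product: 10 tri-O-benzyl-3-(2,4,6-trihydroxyphenyl)apigenin
Conditions: HCl (2 M in MeOH), THF, 40 °C
Reagents that add atoms: none
Why: Acid-catalysed acetal exchange with methanol removes the three MOM groups while benzyl ethers persist, and the only acidic step of the route is placed before the acid-labile benzylic aryl ether exists.

Step 6
Reactants: 11 4'-(benzyloxy)acetophenone
Product: 12 ethyl 3-[4-(benzyloxy)phenyl]-3-oxopropanoate
Conditions: NaH, (EtO)2CO, toluene, 100 °C; then 1 M HCl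
Reagents that add atoms: diethyl carbonate, CCOC(=O)OCC
Why: Crossed Claisen condensation of the ketone enolate with non-enolisable diethyl carbonate, driven by deprotonation of the beta-keto ester formed.

Step 7
Reactants: 12 ethyl 3-[4-(benzyloxy)phenyl]-3-oxopropanoate
Product: 13 ethyl (3R)-3-[4-(benzyloxy)phenyl]-3-hydroxypropanoate
Conditions: [RuCl(p-cymene)((S)-SEGPHOS)]Cl (0.5 mol %), H2 (30 bar), EtOH, 60 °C
Reagents that add atoms: none
Why: Noyori-type asymmetric hydrogenation of a beta-keto ester, in which chelation of both carbonyl oxygens to the chiral Ru-diphosphine hydride fixes the face attacked and the (S)-ligand should give the R carbinol (the descriptor is R because aryl outranks CH2CO2Et), with benzyl ethers inert to this catalyst.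

Step 8
Reactants: 13 ethyl (3R)-3-[4-(benzyloxy)phenyl]-3-hydroxypropanoate
Product: 14 (1R)-1-[4-(benzyloxy)phenyl]propane-1,3-diol
Conditions: LiAlH4, THF, 0 °C; then Na2SO4·10H2O
Reagents that add atoms: none
Why: Hydride reduction of the ester to the primary alcohol does not involve the carbinol centre, and the diol offers a point for enrichment by crystallisation.

Step 9
Reactants: 14 (1R)-1-[4-(benzyloxy)phenyl]propane-1,3-diol
Product: 15 (3R)-3-[4-(benzyloxy)phenyl]-3-hydroxypropyl 4-methylbenzenesulfonate
Conditions: TsCl (1.05 equiv), pyridine, CH2Cl2, 0 °C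
Reagents that add atoms: 4-toluenesulfonyl chloride, Cc1ccc(cc1)S(=O)(=O)Cl
Why: Selective sulfonylation of the primary over the secondary benzylic hydroxyl on steric grounds, as practised on 1-arylpropane-1,3-diols.

Step 10
Reactants: 15 (3R)-3-[4-(benzyloxy)phenyl]-3-hydroxypropyl 4-methylbenzenesulfonate
Product: 16 (1R)-1-[4-(benzyloxy)phenyl]-3-bromopropan-1-ol
Conditions: LiBr, acetone, 50 °C
Reagents that add atoms: lithium bromide, [Li+].[Br-]
Why: Finkelstein-type SN2 displacement at the primary carbon under neutral conditions leaves the benzylic carbinol and its configuration untouched.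

Step 11
Reactants: 10 tri-O-benzyl-3-(2,4,6-trihydroxyphenyl)apigenin; 16 (1R)-1-[4-(benzyloxy)phenyl]-3-bromopropan-1-ol
Product: 17 bromo ether (5,7-bis(benzyloxy)-2-[4-(benzyloxy)phenyl]-3-{4-[(1S)-1-[4-(benzyloxy)phenyl]-3-bromopropoxy]-2,6-dihydroxyphenyl}chromen-4-one)
Conditions: 16 (0.95 equiv), PPh3, DIAD, toluene-THF, -10 °C to rt
Reagents that add atoms: none
Why: Mitsunobu etherification, known for 3-halo-1-arylpropan-1-ols with phenols, inverts the carbinol carbon (R to S) by SN2 attack of the phenoxide on the alkoxyphosphonium salt; the para hydroxyl should react first because both ortho hydroxyls lie buried between the 2-aryl group and the C4 carbonyl (to which they can hydrogen-bond), and low temperature in a weakly polar solvent disfavours ionisation.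

Step 12
Reactants: 17 bromo ether
Product: 20 tetra-O-benzyl biflavonoid (5,7-bis(benzyloxy)-2-[4-(benzyloxy)phenyl]-3-{(2S)-2-[4-(benzyloxy)phenyl]-5,7-dihydroxychroman-6-yl}chromen-4-one), via dilithium bis(phenoxide) 18 (not isolated), via cyclohexadienone 19 (not isolated)
Conditions: LiOt-Bu (2.1 equiv), toluene (0.005 M), 80 °C; then 1 M HCl
Reagents that add atoms: none
Why: Two equivalents of LiOt-Bu turn 17 into the dilithium bis(phenoxide) 18, in which the ring CH carbon lying between a phenoxide carbon and the ether-bearing carbon (ortho to one O-Li, para to the other) displaces the primary bromide by SN2 to give cyclohexadienone 19, and loss of the now acidic C4a''-H restores the arene as the phenoxide of 20. The closest known reactions are the ring-forming ortho C-alkylation of phenoxides by tethered halides or sulfonates (Ar2-6 aryl participation) and the base-mediated C-alkylation of phloroglucinols. Ring C'' closes in the 6-exo-tet mode with the enolate C5''=C4a'' bond outside the new ring, over the arene face, on the same trajectory as the cyclialkylation of 3-aryloxypropyl electrophiles to chromans. No lasting stereocentre is created, because sp3 C4a'' of 19 is flattened again on tautomerisation, and C2'' keeps its S configuration since it bears no acidic hydrogen and, with the 4'''-oxygen benzylated, cannot expel the aryloxide by way of a quinone methide. The step needs C- rather than O-alkylation, which the substrate secures because intramolecular O-attack would require a meta-bridged eight-membered ring, both phenoxide oxygens are screened by the flavone and held in tight lithium aggregates in toluene, and high dilution holds back intermolecular etherification. Site selectivity needs no control, as the two CH carbons are exchanged by rotation about the C3-aryl bond and each leads to the same 6''-linked chroman.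

Step 13
Reactants: 20 tetra-O-benzyl biflavonoid
Product: 21 CNP0304187.1 (5,7-dihydroxy-3-[(2S)-5,7-dihydroxy-2-(4-hydroxyphenyl)chroman-6-yl]-2-(4-hydroxyphenyl)chromen-4-one)
Conditions: H2 (1 atm), 10% Pd/C, THF-MeOH, rt
Reagents that add atoms: none
Why: Catalytic hydrogenolysis of the four benzyl aryl ethers, under mild conditions that the cyclic benzylic C2''-O1'' bond of flavans and the tetrasubstituted C2=C3 bond of the flavone are known to survive, so the S configuration is retained.

Compound list
1 | apigenin | O=c1cc(-c2ccc(O)cc2)oc2cc(O)cc(O)c12 | starting material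
2 | tri-O-benzylapigenin | O=c1cc(-c2ccc(OCc3ccccc3)cc2)oc2cc(OCc3ccccc3)cc(OCc3ccccc3)c12 | intermediate
3 | 3-lithio-tri-O-benzylapigenin | O=c1c([Li])c(-c2ccc(OCc3ccccc3)cc2)oc2cc(OCc3ccccc3)cc(OCc3ccccc3)c12 | intermediate
4 | tri-O-benzyl-3-iodoapigenin | O=c1c(I)c(-c2ccc(OCc3ccccc3)cc2)oc2cc(OCc3ccccc3)cc(OCc3ccccc3)c12 | intermediate
5 | phloroglucinol | Oc1cc(O)cc(O)c1 | starting material
6 | 1,3,5-tris(methoxymethoxy)benzene | COCOc1cc(OCOC)cc(OCOC)c1 | intermediate
7 | 2,4,6-tris(methoxymethoxy)phenyllithium | [Li]c1c(OCOC)cc(OCOC)cc1OCOC | intermediate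
8 | 2,4,6-tris(methoxymethoxy)phenylzinc chloride | Cl[Zn]c1c(OCOC)cc(OCOC)cc1OCOC | intermediate
9 | 5,7-bis(benzyloxy)-2-[4-(benzyloxy)phenyl]-3-[2,4,6-tris(methoxymethoxy)phenyl]chromen-4-one | O=c1c(-c2c(OCOC)cc(OCOC)cc2OCOC)c(-c2ccc(OCc3ccccc3)cc2)oc2cc(OCc3ccccc3)cc(OCc3ccccc3)c12 | intermediate
10 | 5,7-bis(benzyloxy)-2-[4-(benzyloxy)phenyl]-3-(2,4,6-trihydroxyphenyl)chromen-4-one | O=c1c(-c2c(O)cc(O)cc2O)c(-c2ccc(OCc3ccccc3)cc2)oc2cc(OCc3ccccc3)cc(OCc3ccccc3)c12 | intermediate
11 | 4'-(benzyloxy)acetophenone | CC(=O)c1ccc(OCc2ccccc2)cc1 | starting material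
12 | ethyl 3-[4-(benzyloxy)phenyl]-3-oxopropanoate | CCOC(=O)CC(=O)c1ccc(OCc2ccccc2)cc1 | intermediate
13 | ethyl (3R)-3-[4-(benzyloxy)phenyl]-3-hydroxypropanoate | CCOC(=O)C[C@@H](O)c1ccc(OCc2ccccc2)cc1 | intermediate
14 | (1R)-1-[4-(benzyloxy)phenyl]propane-1,3-diol | OCC[C@@H](O)c1ccc(OCc2ccccc2)cc1 | intermediate
15 | (3R)-3-[4-(benzyloxy)phenyl]-3-hydroxypropyl 4-methylbenzenesulfonate | Cc1ccc(cc1)S(=O)(=O)OCC[C@@H](O)c1ccc(OCc2ccccc2)cc1 | intermediate
16 | (1R)-1-[4-(benzyloxy)phenyl]-3-bromopropan-1-ol | BrCC[C@@H](O)c1ccc(OCc2ccccc2)cc1 | intermediate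
17 | 5,7-bis(benzyloxy)-2-[4-(benzyloxy)phenyl]-3-{4-[(1S)-1-[4-(benzyloxy)phenyl]-3-bromopropoxy]-2,6-dihydroxyphenyl}chromen-4-one | O=c1c(-c2c(O)cc(O[C@@H](CCBr)c3ccc(OCc4ccccc4)cc3)cc2O)c(-c2ccc(OCc3ccccc3)cc2)oc2cc(OCc3ccccc3)cc(OCc3ccccc3)c12 | intermediate
18 | dilithium bis(phenoxide) of 17 | [Li+].[Li+].O=c1c(-c2c([O-])cc(O[C@@H](CCBr)c3ccc(OCc4ccccc4)cc3)cc2[O-])c(-c2ccc(OCc3ccccc3)cc2)oc2cc(OCc3ccccc3)cc(OCc3ccccc3)c12 | intermediate
19 | lithium salt of the (2S)-4a-H-chroman-5-one dienone (C4a'' sp3, configuration there not defined) | [Li+].O=c1c(C2=C([O-])C=C3O[C@H](c4ccc(OCc5ccccc5)cc4)CCC3C2=O)c(-c2ccc(OCc3ccccc3)cc2)oc2cc(OCc3ccccc3)cc(OCc3ccccc3)c12 | intermediate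
20 | 5,7-bis(benzyloxy)-2-[4-(benzyloxy)phenyl]-3-{(2S)-2-[4-(benzyloxy)phenyl]-5,7-dihydroxychroman-6-yl}chromen-4-one | O=c1c(-c2c(O)cc3c(c2O)CC[C@@H](c2ccc(OCc4ccccc4)cc2)O3)c(-c2ccc(OCc3ccccc3)cc2)oc2cc(OCc3ccccc3)cc(OCc3ccccc3)c12 | intermediate
21 | CNP0304187.1, 5,7-dihydroxy-3-[(2S)-5,7-dihydroxy-2-(4-hydroxyphenyl)chroman-6-yl]-2-(4-hydroxyphenyl)chromen-4-one | O=c1c(-c2c(O)cc3c(c2O)CC[C@@H](c2ccc(O)cc2)O3)c(-c2ccc(O)cc2)oc2cc(O)cc(O)c12 | target

Total step count: 13.
Longest linear sequence: 8 steps (steps 6 to 13, from 11). The apigenin branch runs over 7 steps and the phloroglucinol branch over 6.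

Steps most likely to fail

1. Step 12.
- What may go wrong: C-alkylation by an unactivated primary bromide may be slow. Intermolecular O-alkylation with oligomerisation, base-induced loss of HBr from the chain, or addition of an ortho phenoxide to C2 of the pyranone with ring opening could then take over.
- Fallback (same bond, transition-metal instead of phenoxide chemistry): setting out from 17, one equivalent of N-iodosuccinimide in DMF at 0 °C should iodinate one of the two equivalent, most activated CH positions of ring A'' to give the iodoaryl bromide F1. An intramolecular nickel-catalysed reductive cross-electrophile coupling of the aryl iodide with the alkyl bromide (NiI2, 4,4'-di-tert-butyl-2,2'-bipyridine, Zn, DMA, 60 °C) should then form C4''-C4a'' and come back to the route at 20.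

2. Step 11.
- What may go wrong: discrimination between the para and the two ortho hydroxyls may be poor, etherification may occur twice, and the electron-rich benzylic alkoxyphosphonium salt may partly ionise, eroding the enantiomeric purity.
- Fallback (protecting-group relay instead of steric selection in the bond-forming step): setting out from 10, the much more size-sensitive TIPSCl (one equivalent, imidazole, DMF, 0 °C) should silylate only the para hydroxyl to give the silyl ether F2. Acetylation (Ac2O, pyridine) gives the silyl ether diacetate F3, and TBAF buffered with AcOH in THF at 0 °C frees the para phenol diacetate F4. Mitsunobu reaction with 16 under the conditions of step 11, now on a single free hydroxyl, gives the bromo ether diacetate F5. Brief methanolysis (K2CO3, MeOH-THF, 0 °C) removes both acetates and rejoins the route at 17.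

3. Step 4.
- What may go wrong: transmetalation and reductive elimination between two doubly ortho-substituted partners may be slow, leaving room for hydrodeiodination of the flavone and homocoupling of the arylzinc.
- Fallback (roles of the two partners exchanged): setting out from 2 and 6, the 3-lithioflavone 3 generated as in step 2 is transmetalated with ZnCl2 to the flavon-3-ylzinc chloride F6. Aryllithium 7 generated as in step 4 is quenched with I2 to give 2-iodo-1,3,5-tris(methoxymethoxy)benzene F7. The two are joined by Negishi coupling (Pd2(dba)3, SPhos, THF, 65 °C), which comes back to the route at 9.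

Further compounds
F1 | step 12 | 5,7-bis(benzyloxy)-2-[4-(benzyloxy)phenyl]-3-{4-[(1S)-1-[4-(benzyloxy)phenyl]-3-bromopropoxy]-2,6-dihydroxy-3-iodophenyl}chromen-4-one | O=c1c(-c2c(O)c(I)c(O[C@@H](CCBr)c3ccc(OCc4ccccc4)cc3)cc2O)c(-c2ccc(OCc3ccccc3)cc2)oc2cc(OCc3ccccc3)cc(OCc3ccccc3)c12
F2 | step 11 | 5,7-bis(benzyloxy)-2-[4-(benzyloxy)phenyl]-3-{2,6-dihydroxy-4-[tri(propan-2-yl)silyloxy]phenyl}chromen-4-one | O=c1c(-c2c(O)cc(O[Si](C(C)C)(C(C)C)C(C)C)cc2O)c(-c2ccc(OCc3ccccc3)cc2)oc2cc(OCc3ccccc3)cc(OCc3ccccc3)c12
F3 | step 11 | 2-{5,7-bis(benzyloxy)-2-[4-(benzyloxy)phenyl]-4-oxochromen-3-yl}-5-[tri(propan-2-yl)silyloxy]benzene-1,3-diyl diacetate | O=c1c(-c2c(OC(C)=O)cc(O[Si](C(C)C)(C(C)C)C(C)C)cc2OC(C)=O)c(-c2ccc(OCc3ccccc3)cc2)oc2cc(OCc3ccccc3)cc(OCc3ccccc3)c12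
F4 | step 11 | 2-{5,7-bis(benzyloxy)-2-[4-(benzyloxy)phenyl]-4-oxochromen-3-yl}-5-hydroxybenzene-1,3-diyl diacetate | O=c1c(-c2c(OC(C)=O)cc(O)cc2OC(C)=O)c(-c2ccc(OCc3ccccc3)cc2)oc2cc(OCc3ccccc3)cc(OCc3ccccc3)c12
F5 | step 11 | 2-{5,7-bis(benzyloxy)-2-[4-(benzyloxy)phenyl]-4-oxochromen-3-yl}-5-[(1S)-1-[4-(benzyloxy)phenyl]-3-bromopropoxy]benzene-1,3-diyl diacetate | O=c1c(-c2c(OC(C)=O)cc(O[C@@H](CCBr)c3ccc(OCc4ccccc4)cc3)cc2OC(C)=O)c(-c2ccc(OCc3ccccc3)cc2)oc2cc(OCc3ccccc3)cc(OCc3ccccc3)c12
F6 | step 4 | {5,7-bis(benzyloxy)-2-[4-(benzyloxy)phenyl]-4-oxochromen-3-yl}zinc chloride | O=c1c([Zn]Cl)c(-c2ccc(OCc3ccccc3)cc2)oc2cc(OCc3ccccc3)cc(OCc3ccccc3)c12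
F7 | step 4 | 2-iodo-1,3,5-tris(methoxymethoxy)benzene | COCOc1cc(OCOC)c(I)c(OCOC)c1
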